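**Retrosynthetic overview**
- 5,7-Dihydroxy-3,6,8,4'-tetramethoxyflavone (achiral) comes from flavone 10, its 5-O-methyl-7-O-isopropyl ether, by one Lewis-acid dealkylation that frees the chelated 5-OH and the 7-OH.
- Key disconnection: the O1–C8a bond of the pyranone ring C, so 10 comes from the open 1,3-diketone 9 by anodic C–H/O–H coupling. The feature used is that C8a is the only C–H carbon of ring A and sits para to the C6 methoxy and ortho to the C8 methoxy, so an oxidised ring A accepts oxygen exactly there and no phenol ortho to the acyl group has to be built.
- 9 is cut at C3–C4 by a crossed Claisen condensation into benzoate 5 and α-methoxy ketone 8.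
- 5 comes from methyl syringate (O-isopropylation, bromination, copper methoxylation); 8 comes from anisole and methoxyacetyl chloride.
- Ring order: rings A and B are bought as benzenes; ring C is the only ring made, in step 6.

Key step: step 6

Remark: the target has no stereocentre, so the "single enantiomer" is the achiral compound itself. Diketone 9 is racemic at C2 in its diketo form, and that centre becomes sp2 in step 6.

**Route**

Step 1
Reactants: 1 methyl syringate; 2 2-bromopropane
Product: 3 methyl 4-isopropoxy-3,5-dimethoxybenzoate
Conditions: K2CO3, DMF, 70 °C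
Reagents that add atoms: none
Why: Williamson ether synthesis: the phenoxide of 1, although flanked by two methoxy groups, is alkylated at oxygen by the secondary bromide in DMF (SN2), and the methyl ester is inert to carbonate.

Step 2
Reactants: 3 methyl 4-isopropoxy-3,5-dimethoxybenzoate
Product: 4 methyl 2-bromo-4-isopropoxy-3,5-dimethoxybenzoate
Conditions: NBS (1.05 equiv), MeCN, 0 °C to rt, dark
Reagents that add atoms: N-bromosuccinimide, O=C1CCC(=O)N1Br
Why: Electrophilic aromatic bromination: C2 and C6 are equivalent, each ortho to one methoxy and para to the other, and the first bromine together with the ester deactivates the ring enough for one equivalent of NBS to stop at the monobromide.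

Step 3
Reactants: 4 methyl 2-bromo-4-isopropoxy-3,5-dimethoxybenzoate
Product: 5 methyl 4-isopropoxy-2,3,5-trimethoxybenzoate
Conditions: NaOMe (5 equiv), CuBr (15 mol%), dry MeOH–DMF, 105 °C
Reagents that add atoms: sodium methoxide, [Na+].[O-]C
Why: Ullmann-type copper-catalysed C–O coupling: the ortho ester assists insertion of copper(I) into the C–Br bond, methoxide displaces bromide, and methoxide exchange at the methyl ester is degenerate, so the ester survives under dry conditions.

Step 4
Reactants: 6 anisole; 7 methoxyacetyl chloride
Product: 8 2-methoxy-1-(4-methoxyphenyl)ethanone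
Conditions: AlCl3 (1.2 equiv), CH2Cl2, 0 °C to rt; ice/aq. HCl
Reagents that add atoms: none
Why: Friedel–Crafts acylation: the methoxy group directs the acylium-type electrophile to the para position, the deactivated aryl ketone does not react again, and the low temperature keeps AlCl3 from cleaving the ethers.

Step 5
Reactants: 5 methyl 4-isopropoxy-2,3,5-trimethoxybenzoate; 8 2-methoxy-1-(4-methoxyphenyl)ethanone
Product: 9 1-(4-isopropoxy-2,3,5-trimethoxyphenyl)-2-methoxy-3-(4-methoxyphenyl)propane-1,3-dione (racemic at C2)
Conditions: NaH (2.5 equiv), THF, reflux; then cold 1 M HCl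
Reagents that add atoms: none
Why: Crossed Claisen condensation: only ketone 8 can form an enolate (5 has no α-hydrogen), the enolate adds to the ester carbonyl with loss of methoxide, and deprotonation of the product at its remaining C2–H pulls the equilibrium to the diketonate; C2 of 9 forms racemic, which is of no consequence.

Step 6
Reactants: 9 1-(4-isopropoxy-2,3,5-trimethoxyphenyl)-2-methoxy-3-(4-methoxyphenyl)propane-1,3-dione
Product: 10 7-isopropoxy-3,5,6,8-tetramethoxy-2-(4-methoxyphenyl)-4H-chromen-4-one
Conditions: undivided cell, graphite anode, Pt cathode, constant current (ca. 3 mA cm−2, 2.2 F mol−1), Bu4NPF6 (0.1 M), dry HFIP, rt, Ar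
Reagents that add atoms: none
Why: Proposed new method: one-electron oxidation at the anode should take place on the tetraalkoxybenzoyl ring of 9, the most electron-rich π-system, and the oxygen of the anisoyl carbonyl (diketo form) or of its enol then adds to the only C–H carbon of that ring, the future C8a, which is para to one methoxy group and ortho to another; loss of a second electron, of the C8a proton and of the C3–H or O–H proton gives the aromatic chromone. The closest known reaction types are the anodic dehydrogenative lactonisation of biaryl-2-carboxylic acids to benzocoumarins and the oxidative cyclisation of 2-hydroxybenzophenones onto an electron-rich ring to give xanthones; closure of a 1,3-diketone oxygen onto an unfunctionalised arene C–H to make a flavone is not established. The pyranone ring closes in a six-membered mode by O-attack on an arene carbon whose C4a–C8a bond lies inside the new ring (6-endo with respect to the arene), and no stereocentre is formed, the racemic C2 of 9 becoming the sp2 C3 of 10. The step needs oxidation of ring A and not of the anisoyl ring (four alkoxy donors against one), O-attack and not C-attack (the central carbon could reach C8a only through a four-membered ring), and attack at the C–H carbon and not at an alkoxy-bearing carbon (only the C–H adduct can rearomatise by proton loss). Over-oxidation of 10 should be held back by HFIP, which hydrogen-bonds the basic pyranone carbonyl, by excluding water and nucleophilic alcohols so that the para-dimethoxy pair gives no quinone or quinone ketal, and by stopping the electrolysis at little more than 2 F mol−1.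

Step 7
Reactants: 10 7-isopropoxy-3,5,6,8-tetramethoxy-2-(4-methoxyphenyl)-4H-chromen-4-one
Product: 11 5,7-dihydroxy-3,6,8-trimethoxy-2-(4-methoxyphenyl)-4H-chromen-4-one
Conditions: BCl3 (3 equiv), CH2Cl2, −78 to 0 °C; then H2O
Reagents that add atoms: none
Why: Lewis-acid ether cleavage: boron held in the six-membered chelate between the C4 carbonyl and O5 delivers chloride to the 5-O-methyl group, and the secondary 7-O-isopropyl group leaves by an SN1-like path far faster than the unchelated 3-, 6-, 8- and 4'-methyl ethers, which should persist at or below 0 °C.

**Compound list**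
1 | methyl syringate (methyl 4-hydroxy-3,5-dimethoxybenzoate) | COC(=O)c1cc(OC)c(O)c(OC)c1 | starting material
2 | 2-bromopropane | CC(C)Br | starting material
3 | methyl 4-isopropoxy-3,5-dimethoxybenzoate | COC(=O)c1cc(OC)c(OC(C)C)c(OC)c1 | intermediate
4 | methyl 2-bromo-4-isopropoxy-3,5-dimethoxybenzoate | COC(=O)c1cc(OC)c(OC(C)C)c(OC)c1Br | intermediate
5 | methyl 4-isopropoxy-2,3,5-trimethoxybenzoate | COC(=O)c1cc(OC)c(OC(C)C)c(OC)c1OC | intermediate
6 | anisole | COc1ccccc1 | starting material
7 | methoxyacetyl chloride | COCC(Cl)=O | starting material
8 | 2-methoxy-1-(4-methoxyphenyl)ethanone | COCC(=O)c1ccc(OC)cc1 | intermediate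
9 | 1-(4-isopropoxy-2,3,5-trimethoxyphenyl)-2-methoxy-3-(4-methoxyphenyl)propane-1,3-dione (racemic at C2, enolisable) | COc1ccc(C(=O)C(OC)C(=O)c2cc(OC)c(OC(C)C)c(OC)c2OC)cc1 | intermediate
10 | 7-isopropoxy-3,5,6,8-tetramethoxy-2-(4-methoxyphenyl)-4H-chromen-4-one | COc1ccc(-c2oc3c(OC)c(OC(C)C)c(OC)c(OC)c3c(=O)c2OC)cc1 | intermediate
11 | 5,7-dihydroxy-3,6,8-trimethoxy-2-(4-methoxyphenyl)-4H-chromen-4-one | COc1ccc(-c2oc3c(OC)c(O)c(OC)c(O)c3c(=O)c2OC)cc1 | target

**Step count**
Total steps: 7. Longest linear sequence: 6 (steps 1, 2, 3, 5, 6, 7); step 4 is a one-step side branch.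

**Steps most likely to fail**

1. Step 6 (proposed new method). What may go wrong: further oxidation of the penta-oxygenated chromone with oxidative loss of a methyl or isopropyl group towards a quinone; oxidation at the diketone enol followed by coupling through C2; or no closure at all with passivation of the anode.
Fallback by known chemistry (copper-catalysed intramolecular O-arylation of a 2-bromoaryl 1,3-diketone), setting out from 5 and coming back at 10. Ester 5 is brominated at its last free ring position (NBS, MeCN) to methyl 2-bromo-4-isopropoxy-3,5,6-trimethoxybenzoate F1. The doubly flanked ester is saponified (KOH, aq. DMSO, 90 °C) to 2-bromo-4-isopropoxy-3,5,6-trimethoxybenzoic acid F2. Oxalyl chloride with catalytic DMF in CH2Cl2 converts this into 2-bromo-4-isopropoxy-3,5,6-trimethoxybenzoyl chloride F3. The lithium enolate of 8 (LiHMDS, 2.2 equiv, THF, −78 °C) is acylated at carbon by F3 to give 1-(2-bromo-4-isopropoxy-3,5,6-trimethoxyphenyl)-2-methoxy-3-(4-methoxyphenyl)propane-1,3-dione F4. CuI (10 mol%) and K2CO3 in DMF at 110 °C then close the O1–C8a bond by Ullmann-type O-arylation of the enolate and give 10.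

2. Step 7. What may go wrong: loss of further methyl groups (the 6-O-methyl next to the boron-bound 5-oxygen, or the 3-O-methyl beside the carbonyl), or incomplete removal of the isopropyl group at the low temperature needed for selectivity.
Fallback, setting out from 10 and coming back at 11: the two dealkylations are done separately with reagents of different reach. Anhydrous AlCl3 in MeCN (rt to 50 °C), a nitrile-moderated Lewis acid, should act only through the carbonyl chelate and give 5-hydroxy-7-isopropoxy-3,6,8-trimethoxy-2-(4-methoxyphenyl)-4H-chromen-4-one F5. TiCl4 in CH2Cl2 at 0 °C then removes the secondary isopropyl group and gives 11. If AlCl3 already removes the isopropyl group, 11 is reached directly.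

3. Step 5. What may go wrong: sluggish acylation of the enolate by the electron-rich, ortho-substituted ester, so that self-aldol condensation of 8 takes over, or retro-Claisen cleavage of the diketone during work-up.
Fallback, setting out from 5 and coming back at 9: the thermodynamic ester condensation is replaced by kinetic C-acylation with an acid chloride. LiOH in aq. THF gives 4-isopropoxy-2,3,5-trimethoxybenzoic acid F6. Oxalyl chloride with catalytic DMF gives 4-isopropoxy-2,3,5-trimethoxybenzoyl chloride F7. This is added to the preformed lithium enolate of 8 (LiHMDS, 2.2 equiv, THF, −78 °C) to give 9 after mild acidic quench.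

**Further compounds**
F1 | step 6 | methyl 2-bromo-4-isopropoxy-3,5,6-trimethoxybenzoate | COC(=O)c1c(Br)c(OC)c(OC(C)C)c(OC)c1OC
F2 | step 6 | 2-bromo-4-isopropoxy-3,5,6-trimethoxybenzoic acid | OC(=O)c1c(Br)c(OC)c(OC(C)C)c(OC)c1OC
F3 | step 6 | 2-bromo-4-isopropoxy-3,5,6-trimethoxybenzoyl chloride | ClC(=O)c1c(Br)c(OC)c(OC(C)C)c(OC)c1OC
F4 | step 6 | 1-(2-bromo-4-isopropoxy-3,5,6-trimethoxyphenyl)-2-methoxy-3-(4-methoxyphenyl)propane-1,3-dione | COc1ccc(C(=O)C(OC)C(=O)c2c(Br)c(OC)c(OC(C)C)c(OC)c2OC)cc1
F5 | step 7 | 5-hydroxy-7-isopropoxy-3,6,8-trimethoxy-2-(4-methoxyphenyl)-4H-chromen-4-one | COc1ccc(-c2oc3c(OC)c(OC(C)C)c(OC)c(O)c3c(=O)c2OC)cc1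
F6 | step 5 | 4-isopropoxy-2,3,5-trimethoxybenzoic acid | OC(=O)c1cc(OC)c(OC(C)C)c(OC)c1OC
F7 | step 5 | 4-isopropoxy-2,3,5-trimethoxybenzoyl chloride | ClC(=O)c1cc(OC)c(OC(C)C)c(OC)c1OC
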